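The runs are calculated with made-up constants, and the scatter is random.

If activator is a budget, a flask makes ring up to what its excess over the starting material pays for, and the first chemist argues just that: green carries 1.40 equivalents of activator, an excess of 0.400 of the charge, and its ring reads 35% at 40.0 h, hardly moving in the last interval.

| flask | starting material | activator | remark | time |
|---|---|---|---|---|
| green | 0.020 M | 0.028 M | run made earlier |  |
| red | 0.020 M | 0.084 M | run made earlier |  |
| dawn | 0.020 M | 0.0240 M |  | 2.5 d |
| noon | 0.020 M | 0.0360 M |  | 2.5 d |
| autumn | 0.020 M | 0.0540 M |  | 2.5 d |

| run | time / h | ring / % | starting material / % |
|---|---|---|---|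
| green | 4.00 | 3 | 61 |
| green | 10.0 | 12 | 27 |
| green | 20.0 | 23 | 7 |
| green | 30.0 | 33 | 1 |
| green | 40.0 | 35 | 0 |
| red | 4.00 | 4 | 21 |
| red | 10.0 | 18 | 0 |
| red | 20.0 | 42 | 1 |
| red | 30.0 | 52 | 0 |
| red | 40.0 | 61 | 1 |

(readings scatter by 2 percentage points)

- a species is counted by the starting material in it: one open dimer counts as two

* which of the two there is more of at the end, counted by the starting material in each, dawn (open dimer / ring)
* which of the two there is more of at the end, counted by the starting material in each, noon (open dimer / ring)
* which of the two there is more of at the end, counted by the starting material in each, autumn (open dimer / ring)
* ring at the end, in percent of the starting material charged, dawn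
* ring at the end, in percent of the starting material charged, noon
* ring at the end, in percent of the starting material charged, autumn

The second chemist objects. Red's excess is 8.00 times green's, yet at 40.0 h its ring reads 61% against green's 35%. And at 4.00 h red shows 21% starting material and 4% ring, so 75.0% of the charge sits in something else. She sees a race: reacted material enters a store that either closes to ring or ends as open dimer, and activator tilts that race gradually.

I side with her and read ring against the logarithm of the equivalents. The doubling gain, the points of ring that each doubling of activator adds at a fixed reading time, comes from the two runs at 40.0 h: 16 percentage points.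

The new flasks stop 20.0 h later, and that time needs a correction of its own. Red's starting material reads 0% at 10.0 h and no more than 1% at any later reading, so I read its later ring gains as the store emptying. They fall from 24 points between 10.0 h and 20.0 h to 9 points between 30.0 h and 40.0 h, a factor of 0.375. Applied to red's gain over the preceding 20.0 h, that factor adds 7.1 points, uncertain by a few points at this scatter, and I add it to each flask.

Starting from green, my ring is 38.5% at dawn, 48.1% at noon and 57.7% at autumn. The store should still hold 4.3 points, and I count the rest as open dimer: 57.2%, 47.6% and 38.0%. So open dimer leads at dawn, ring leads at autumn, and noon is a near tie that I call for ring.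

The forecast, on the first chemist's side, sees an “activator budget or equilibrium limit” and gives ring 22%, 47% and 62%, with open dimer, open dimer and ring ahead, which differs from my reckoning at dawn and in the noon mark.

The flasks give ring 39.3% at dawn, 49.7% at noon and 58.9% at autumn, with open dimer 51.0%, 42.5% and 33.7%: open dimer leads at dawn, ring at noon and ring at autumn.

    starting material + activator → activated form (k = 4.40 L mol⁻¹ h⁻¹)
    activated form → ring (k = 0.0450 h⁻¹)
    starting material + activated form → open dimer (k = 6.70 L mol⁻¹ h⁻¹)
    starting material + activated form → side product (k = 0.440 L mol⁻¹ h⁻¹)

Dawn ended with starting material, the limiting reagent, at 1.3% and activator at 40% of its own charge. Take one more flask like dawn, but with 2.05 equivalents of activator. The doubling gain from green, plus the same correction, gives 51.2% ring. That flask gives 52.8% ring and 39.6% open dimer.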